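**Plan**

1. Retrosynthetic cuts: C13–C16 (ring D, Rauhut–Currier), C8–C14 (ring C, enolate alkylation), the O20–C7 lactone bond (exchanged for a temporary O11–C7 γ-lactone), and C9–C10 (radical union of ring A epoxide 9 with acylbutenolide 19).
2. Forward order: ring A (steps 1–5) and the butenolide (steps 6–10) are joined at C9–C10 (step 11); ring C is closed at C8–C14 on the temporary γ-lactone (step 14); the lactone is handed from O11 to O20 while C11 is oxidised (step 15); ring D is closed last (step 17); acetates and the C11 hydroxyl follow (steps 18–20).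
3. Enabling feature: C8 lies between the C7 carboxyl carbon and the C15 ketone (acidic C–H), and C7 can be lactonised to O11, which is 1,3 to C8 across C9, instead of to O20. In that five-membered lactone a side chain on C11 reaches C8 from one face only, so C8–C14 closure gives a 6-oxabicyclo[3.2.1]octenone and fixes the quaternary C8.
4. Chiral pool: C7, C8, C9, C11 and C12 are the five carbons of L-glutamic acid (commercial lactone 12). Its stereocentre (C11) steers C9, templates C8, and is then erased as the C11 ketone that activates C13 for ring D.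
5. Other stereocentres: C5 by copper-catalysed asymmetric conjugate addition, C1 by 1,3-controlled hydride reduction, C10 by equatorial radical attack anti to the axial C4 methyl, C13 by the bridge, C11 by exo-face hydride delivery at the end.

Key step: step 14

Remark: atoms are numbered as in ent-kaurane (C7 lactone carbonyl, C20 lactone CH2O, C6 acetoxymethyl carbon); where a centre is labile or is destroyed in a later step (C8 in 20–22, C15 in 30, the spiro carbon of 9) the expected major isomer is drawn, and C8 of 17 and 18 is left undefined.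

**Route**

Step 1
Reactants: 1 4,4-dimethylcyclohex-2-en-1-one
Product: 3 trans-2-[(dimethylamino)methyl]-3-{[dimethyl(propan-2-yloxy)silyl]methyl}-4,4-dimethylcyclohexan-1-one, via magnesium enolate 2 (not isolated)
Conditions: (i-PrO)Me2SiCH2MgCl (stock solution prepared beforehand from the commercial chlorosilane and Mg), CuBr·SMe2 (5 mol %), Josiphos-type ferrocenyl diphosphine (6 mol %), t-BuOMe, −78 °C; then CH2=NMe2+ I−, THF, −78 → 0 °C
Reagents that add atoms: [(isopropoxydimethylsilyl)methyl]magnesium chloride CC(C)O[Si](C)(C)C[Mg]Cl; N,N-dimethylmethyleneiminium iodide (Eschenmoser's salt) C=[N+](C)C.[I-]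
Why: Copper-catalysed asymmetric conjugate addition of the hydroxymethyl-anion equivalent sets C5 (ligand enantiomer chosen to give the 3S enolate), and the regiodefined magnesium enolate is trapped at C10 by the iminium salt (Mannich reaction) anti to the new C5 substituent.

Step 2
Reactants: 3 trans Mannich base
Product: 5 (3R)-3-{[dimethyl(propan-2-yloxy)silyl]methyl}-4,4-dimethyl-2-methylidenecyclohexan-1-one, via ammonium iodide 4 (not isolated)
Conditions: MeI, CH2Cl2, rt; then sat. aq. NaHCO3, rt
Reagents that add atoms: none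
Why: Exhaustive N-methylation and mild-base β-elimination through the ketone (Hofmann-type, E1cB) is the standard unmasking of a Mannich base to the α-methylene ketone, and bicarbonate is too weak to move the exocyclic double bond into the ring.

Step 3
Reactants: 5 α-methylene ketone
Product: 7 (1S,3R)-3-(hydroxymethyl)-4,4-dimethyl-2-methylidenecyclohexan-1-ol, via silyl allylic alcohol 6 (not isolated)
Conditions: NaBH4, CeCl3·7H2O, MeOH, −78 → −20 °C; then KF, KHCO3, 30 % H2O2, THF/MeOH, rt
Reagents that add atoms: hydrogen peroxide OO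
Why: Luche reduction delivers hydride 1,2 to the enone from the ring face opposite the C5 side chain (axial attack with that chain equatorial, or attack anti to it when axial), placing the C1 hydroxyl cis to C6, and Tamao–Fleming oxidation then converts C–Si into C6–OH with retention (alkoxy exchange on silicon in methanol is without consequence).

Step 4
Reactants: 7 diol
Product: 8 bis(tert-butyldimethylsilyl) ether of 7 (C1–OTBS and C6–OTBS)
Conditions: TBSOTf, 2,6-lutidine, CH2Cl2, −78 → 0 °C
Reagents that add atoms: tert-butyldimethylsilyl triflate CC(C)(C)[Si](C)(C)OS(=O)(=O)C(F)(F)F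
Why: Standard silylation of a primary and a secondary allylic alcohol with the silyl triflate; no stereocentre is touched.

Step 5
Reactants: 8 bis-silyl ether
Product: 9 4-(tert-butyldimethylsilyloxy)-8-[(tert-butyldimethylsilyloxy)methyl]-7,7-dimethyl-1-oxaspiro[2.5]octane (C10–C20 epoxide)
Conditions: mCPBA, NaHCO3, CH2Cl2, 0 °C
Reagents that add atoms: 3-chloroperoxybenzoic acid OOC(=O)c1cccc(Cl)c1
Why: Prilezhaev epoxidation of the electron-rich 1,1-disubstituted exocyclic alkene, expected anti to the axial C4 methyl; the spiro configuration is irrelevant because C10 becomes a planar radical in step 11.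

Step 6
Reactants: 10 (2-hydroxyethyl)triphenylphosphonium bromide
Product: 11 [2-(triethylsilyloxy)ethyl]triphenylphosphonium bromide
Conditions: Et3SiCl, imidazole, CH2Cl2, rt
Reagents that add atoms: chlorotriethylsilane CC[Si](CC)(CC)Cl
Why: Routine O-silylation, so that the derived ylide carries the future C14 oxygen in a form removable beside TBS ethers.

Step 7
Reactants: 12 (S)-5-(hydroxymethyl)dihydrofuran-2(3H)-one
Product: 13 (2S)-5-oxooxolane-2-carbaldehyde
Conditions: Dess–Martin periodinane, CH2Cl2, 0 °C → rt; used crude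
Reagents that add atoms: none
Why: Dess–Martin oxidation under neutral conditions gives the sensitive α-alkoxy aldehyde without epimerising C11.

Step 8
Reactants: 11 silyloxyethylphosphonium bromide; 13 lactone aldehyde
Product: 15 (S)-5-[(Z)-3-(triethylsilyloxy)prop-1-enyl]dihydrofuran-2(3H)-one, via phosphorus ylide 14 (not isolated)
Conditions: NaHMDS, THF, −78 °C; then 13, −78 → 0 °C
Reagents that add atoms: none
Why: Wittig reaction of a non-stabilised ylide under salt-free conditions at low temperature is Z-selective (kinetic cis-oxaphosphetane) and aldehyde-selective beside the lactone, setting the (Z)-C12=C13 geometry the later ring closure needs.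

Step 9
Reactants: 15 (Z)-alkenyl lactone
Product: 17 (5S)-3-acetyl-5-[(Z)-3-(triethylsilyloxy)prop-1-enyl]dihydrofuran-2(3H)-one (C8 epimers), via lithium enolate 16 (not isolated)
Conditions: LiHMDS, THF, −78 °C; then MeC(O)N(OMe)Me, −78 → −20 °C; AcOH quench
Reagents that add atoms: N-methoxy-N-methylacetamide CON(C)C(C)=O
Why: Claisen-type C-acylation of the lactone enolate with a Weinreb amide stops at the chelated tetrahedral adduct, so the acidic β-keto lactone (C15 on C8) is released only on quench.

Step 10
Reactants: 17 α-acetyl lactone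
Product: 19 (5R)-3-acetyl-5-[(Z)-3-(triethylsilyloxy)prop-1-enyl]furan-2(5H)-one, via selenide 18 (not isolated)
Conditions: PhSeCl, pyridine, CH2Cl2, 0 °C; aqueous wash; then 30 % H2O2, CH2Cl2, 0 °C; used at once
Reagents that add atoms: none
Why: α-Selenenylation of the enolised β-keto lactone at C8 and syn-elimination of the selenoxide, which can only take a C9 hydrogen, give the doubly activated butenolide without touching C11.

Step 11
Reactants: 9 ring A spiro-epoxide; 19 acylbutenolide
Product: 20 coupled γ-lactone (O11–C7 lactone; acetyl at C8; ring A at C9 through the new quaternary C10, which carries C20H2OH; (Z)-CH=CH–CH2OSiEt3 at C11; C8/C9 trans, C9/C11 trans)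
Conditions: Cp2TiCl2 (2.5 equiv), Zn dust, THF, rt (gives Cp2TiCl), added slowly to 9 and 19 (1.5 equiv), THF, 0 °C → rt; aq. NaH2PO4 work-up
Reagents that add atoms: none
Why: Nugent–RajanBabu reaction: Cp2TiCl (trivalent titanium) opens the epoxide to the tertiary C10 radical, which adds to C9 of the butenolide (Giese addition), and the 1,3-dicarbonyl radical is reduced to a titanium enolate; C10 is set by equatorial attack anti to the axial C4 methyl and C9 by attack anti to the C11 side chain, each partner being steered by its own neighbouring stereocentre.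

Step 12
Reactants: 20 coupled γ-lactone
Product: 21 allylic alcohol (C14–OH; otherwise as 20)
Conditions: PPTS (cat.), MeOH/CH2Cl2, 0 °C
Reagents that add atoms: none
Why: Acid-catalysed methanolysis removes the unhindered primary triethylsilyl ether much faster than the hindered TBS ethers.

Step 13
Reactants: 21 allylic alcohol
Product: 22 (Z)-allylic bromide (C14–Br; otherwise as 21)
Conditions: CBr4, PPh3, CH2Cl2, −30 → 0 °C; used crude
Reagents that add atoms: carbon tetrabromide BrC(Br)(Br)Br
Why: Appel reaction converts the allylic primary alcohol into the bromide by SN2 displacement with the Z geometry retained, while the neopentyl C20 alcohol cannot be displaced at this temperature.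

Step 14
Reactants: 22 (Z)-allylic bromide
Product: 23 bridged lactone: 1-acetyl-6-oxabicyclo[3.2.1]oct-3-en-7-one carrying ring A on its one-carbon bridge (C9), C20–OH free
Conditions: K2CO3, acetone, 0 °C → rt
Reagents that add atoms: none
Why: K2CO3 deprotonates C8–H, the carbon flanked by the C7 lactone carbonyl and the C15 ketone, and the delocalised enolate displaces bromide at the allylic C14 in an intramolecular SN2 C-alkylation; the closest known reaction type is the cyclising alkylation of β-keto esters with allylic halides. Ring C closes in the 6-exo-tet mode with both enolate carbonyls outside the new ring, and because C8 and C11 are already bridged by the γ-lactone the product is a 6-oxabicyclo[3.2.1]oct-3-en-7-one. The new quaternary stereocentre C8 is controlled by that temporary lactone: the C11 chain can reach C8 only on its own face, which is the face anti to ring A at C9, so the acetyl group ends exo and C7 and C10 become cis on ring C as in the target. C- over O-alkylation is secured by ring size (six against eight), SN2 over SN2′ likewise (six against four), and the Z geometry of C12=C13 keeps C14 within reach of C8. The free C20 hydroxyl does not interfere because the enolate deactivates the lactone carbonyl towards acyl transfer until the alkylation is over.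

Step 15
Reactants: 23 bridged lactone
Product: 25 spiro δ-lactone cyclohexenone (O20–C7 lactone cis-fused to ring C; C8 acetyl; C11 ketone; C12=C13), via δ-lactone allylic alcohol 24 (not isolated)
Conditions: DBU (0.2 equiv), activated MnO2, CH2Cl2, rt
Reagents that add atoms: none
Why: Base-catalysed transesterification moves the C7 acyl group from O11 to the neighbouring C20 hydroxyl (six-membered transition state, strain release of the bridged lactone), and MnO2, which oxidises allylic but not saturated primary alcohols, removes the liberated C11 allylic alcohol irreversibly as the enone, so the lactone exchange is drawn to completion and the auxiliary C11 stereocentre is erased.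

Step 16
Reactants: 25 methyl ketone enone
Product: 26 vinyl ketone (C15(=O)–C16H=C17H2 on C8; otherwise as 25)
Conditions: (CH2O)n, i-Pr2NH2+ CF3CO2−, THF, 65 °C
Reagents that add atoms: formaldehyde (as paraformaldehyde) C=O
Why: Direct α-methylenation (Mannich reaction then elimination) with formaldehyde and a secondary ammonium trifluoroacetate acts on the methyl ketone, the only position that can both enolise and eliminate, since C9 has no second hydrogen.

Step 17
Reactants: 26 vinyl ketone
Product: 27 1,6-bis-O-TBS 11,15-dioxo tetracycle (rings C and D as bicyclo[3.2.1]octane; C16=C17 methylidene)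
Conditions: PMe3 (20 mol %), t-AmOH, rt, dilute
Reagents that add atoms: none
Why: Intramolecular Rauhut–Currier reaction: the phosphine adds to the unhindered vinyl ketone terminus C17, the enolate carbon C16 adds to C13 of the cyclohexenone from the only face it can reach (C15 sits on the face of ring C opposite the lactone), and proton transfer with loss of the phosphine restores the C16 methylidene, closing ring D with C13 set by the bridge.

Step 18
Reactants: 27 bis-silyl ether
Product: 29 1,6-di-O-acetyl 11,15-dioxo tetracycle (11-oxo precursor of the target), via diol 28 (not isolated)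
Conditions: HF·pyridine, THF, 0 °C → rt; then Ac2O, DMAP, pyridine, rt
Reagents that add atoms: acetic anhydride CC(=O)OC(C)=O
Why: Fluoride cleaves both TBS ethers and the only two hydroxyls present are acetylated, C11 still being a ketone, so no selectivity among hydroxyls is needed.

Step 19
Reactants: 29 diacetate diketone
Product: 30 11,15-diol (11S as in the target; C15 hydroxyl on the face of ring D turned towards C9)
Conditions: NaBH4, CeCl3·7H2O, MeOH, −78 → 0 °C
Reagents that add atoms: none
Why: Luche reduction reduces both ketones 1,2 without touching lactone or acetates; at C11 hydride should enter from the exo face (the side of the C14 bridge) because the endo face is shielded by the C15–C16 bridge, giving the axial 11-hydroxyl, and the C15 configuration is immaterial.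

Step 20
Reactants: 30 diol
Product: 31 Rabdosin B
Conditions: activated MnO2, CH2Cl2, rt
Reagents that add atoms: none
Why: MnO2 oxidises only the allylic C15 alcohol back to the enone and leaves the saturated, hindered C11 alcohol.

**Compound list**

1 | 4,4-dimethylcyclohex-2-en-1-one | CC1(C)CCC(=O)C=C1 | starting material
2 | chloromagnesium enolate of (3S)-3-{[dimethyl(propan-2-yloxy)silyl]methyl}-4,4-dimethylcyclohexanone | CC(C)O[Si](C)(C)C[C@H]1C=C(O[Mg]Cl)CCC1(C)C | intermediate (not isolated)
3 | trans-2-[(dimethylamino)methyl]-3-{[dimethyl(propan-2-yloxy)silyl]methyl}-4,4-dimethylcyclohexan-1-one | CN(C)C[C@@H]1C(=O)CCC(C)(C)[C@H]1C[Si](C)(C)OC(C)C | intermediate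
4 | trimethylammonium iodide of 3 | C[N+](C)(C)C[C@@H]1C(=O)CCC(C)(C)[C@H]1C[Si](C)(C)OC(C)C.[I-] | intermediate (not isolated)
5 | (3R)-3-{[dimethyl(propan-2-yloxy)silyl]methyl}-4,4-dimethyl-2-methylidenecyclohexan-1-one | C=C1C(=O)CCC(C)(C)[C@H]1C[Si](C)(C)OC(C)C | intermediate
6 | (1S,3R)-3-{[dimethyl(propan-2-yloxy)silyl]methyl}-4,4-dimethyl-2-methylidenecyclohexan-1-ol | C=C1[C@@H](O)CCC(C)(C)[C@H]1C[Si](C)(C)OC(C)C | intermediate (not isolated)
7 | (1S,3R)-3-(hydroxymethyl)-4,4-dimethyl-2-methylidenecyclohexan-1-ol | C=C1[C@@H](O)CCC(C)(C)[C@H]1CO | intermediate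
8 | bis(tert-butyldimethylsilyl) ether of 7 | C=C1[C@@H](O[Si](C)(C)C(C)(C)C)CCC(C)(C)[C@H]1CO[Si](C)(C)C(C)(C)C | intermediate
9 | 4-(tert-butyldimethylsilyloxy)-8-[(tert-butyldimethylsilyloxy)methyl]-7,7-dimethyl-1-oxaspiro[2.5]octane | O1C[C@]12[C@@H](O[Si](C)(C)C(C)(C)C)CCC(C)(C)[C@H]2CO[Si](C)(C)C(C)(C)C | intermediate
10 | (2-hydroxyethyl)triphenylphosphonium bromide | OCC[P+](c1ccccc1)(c1ccccc1)c1ccccc1.[Br-] | starting material
11 | [2-(triethylsilyloxy)ethyl]triphenylphosphonium bromide | CC[Si](CC)(CC)OCC[P+](c1ccccc1)(c1ccccc1)c1ccccc1.[Br-] | intermediate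
12 | (S)-5-(hydroxymethyl)dihydrofuran-2(3H)-one | O=C1CC[C@@H](CO)O1 | starting material
13 | (2S)-5-oxooxolane-2-carbaldehyde | O=C1CC[C@@H](C=O)O1 | intermediate
14 | [2-(triethylsilyloxy)ethylidene]triphenylphosphorane | CC[Si](CC)(CC)OCC=P(c1ccccc1)(c1ccccc1)c1ccccc1 | intermediate (not isolated)
15 | (S)-5-[(Z)-3-(triethylsilyloxy)prop-1-enyl]dihydrofuran-2(3H)-one | O=C1CC[C@@H](/C=C\CO[Si](CC)(CC)CC)O1 | intermediate
16 | lithium enolate of 15 | [Li]OC1=CC[C@@H](/C=C\CO[Si](CC)(CC)CC)O1 | intermediate (not isolated)
17 | (5S)-3-acetyl-5-[(Z)-3-(triethylsilyloxy)prop-1-enyl]dihydrofuran-2(3H)-one (C8 epimers) | CC(=O)C1C[C@@H](/C=C\CO[Si](CC)(CC)CC)OC1=O | intermediate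
18 | 3-acetyl-3-(phenylselanyl) derivative of 15 (C8 epimers) | CC(=O)C1([Se]c2ccccc2)C[C@@H](/C=C\CO[Si](CC)(CC)CC)OC1=O | intermediate (not isolated)
19 | (5R)-3-acetyl-5-[(Z)-3-(triethylsilyloxy)prop-1-enyl]furan-2(5H)-one | CC(=O)C1=C[C@@H](/C=C\CO[Si](CC)(CC)CC)OC1=O | intermediate
20 | coupled γ-lactone (C14–OSiEt3, C20–OH) | CC(=O)[C@@H]1C(=O)O[C@H](/C=C\CO[Si](CC)(CC)CC)[C@H]1[C@]2(CO)[C@@H](O[Si](C)(C)C(C)(C)C)CCC(C)(C)[C@H]2CO[Si](C)(C)C(C)(C)C | intermediate
21 | coupled γ-lactone, (Z)-allylic alcohol (C14–OH) | CC(=O)[C@@H]1C(=O)O[C@H](/C=C\CO)[C@H]1[C@]2(CO)[C@@H](O[Si](C)(C)C(C)(C)C)CCC(C)(C)[C@H]2CO[Si](C)(C)C(C)(C)C | intermediate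
22 | coupled γ-lactone, (Z)-allylic bromide (C14–Br) | CC(=O)[C@@H]1C(=O)O[C@H](/C=C\CBr)[C@H]1[C@]2(CO)[C@@H](O[Si](C)(C)C(C)(C)C)CCC(C)(C)[C@H]2CO[Si](C)(C)C(C)(C)C | intermediate
23 | bridged lactone, 1-acetyl-6-oxabicyclo[3.2.1]oct-3-en-7-one with ring A at C9 | CC(=O)[C@]23CC=C[C@@H](OC3=O)[C@H]2[C@]1(CO)[C@@H](O[Si](C)(C)C(C)(C)C)CCC(C)(C)[C@H]1CO[Si](C)(C)C(C)(C)C | intermediate
24 | spiro δ-lactone with 11-epi allylic alcohol | CC(=O)[C@]23CC=C[C@@H](O)[C@H]2[C@]1(COC3=O)[C@@H](O[Si](C)(C)C(C)(C)C)CCC(C)(C)[C@H]1CO[Si](C)(C)C(C)(C)C | intermediate (not isolated)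
25 | spiro δ-lactone cyclohexenone, C8 acetyl | CC(=O)[C@]23CC=CC(=O)[C@H]2[C@]1(COC3=O)[C@@H](O[Si](C)(C)C(C)(C)C)CCC(C)(C)[C@H]1CO[Si](C)(C)C(C)(C)C | intermediate
26 | spiro δ-lactone cyclohexenone, C8 acryloyl | C=CC(=O)[C@]23CC=CC(=O)[C@H]2[C@]1(COC3=O)[C@@H](O[Si](C)(C)C(C)(C)C)CCC(C)(C)[C@H]1CO[Si](C)(C)C(C)(C)C | intermediate
27 | 1,6-bis-O-TBS 11,15-dioxo tetracycle | C=C1C(=O)[C@]23C[C@H]1CC(=O)[C@H]2[C@]1(COC3=O)[C@@H](O[Si](C)(C)C(C)(C)C)CCC(C)(C)[C@H]1CO[Si](C)(C)C(C)(C)C | intermediate
28 | 1,6-diol 11,15-dioxo tetracycle | C=C1C(=O)[C@]23C[C@H]1CC(=O)[C@H]2[C@]1(COC3=O)[C@@H](O)CCC(C)(C)[C@H]1CO | intermediate (not isolated)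
29 | 11-oxo Rabdosin B (1,6-diacetate, 11,15-dione) | C=C1C(=O)[C@]23C[C@H]1CC(=O)[C@H]2[C@]1(COC3=O)[C@@H](OC(C)=O)CCC(C)(C)[C@H]1COC(C)=O | intermediate
30 | 15-deoxo-15-hydroxy Rabdosin B (11,15-diol) | C=C1[C@@H](O)[C@]23C[C@H]1C[C@H](O)[C@H]2[C@]1(COC3=O)[C@@H](OC(C)=O)CCC(C)(C)[C@H]1COC(C)=O | intermediate
31 | Rabdosin B | C=C1C(=O)[C@]23C[C@H]1C[C@H](O)[C@H]2[C@]1(COC3=O)[C@@H](OC(C)=O)CCC(C)(C)[C@H]1COC(C)=O | target

**Count and risks**

Total: 20 steps. Longest linear sequence: 15 steps (steps 1–5, then 11–20).

Step 11 (fragment union). The doubly activated butenolide may be reduced or oligomerised by trivalent titanium, may lose configuration at C11 by γ-deprotonation, or may capture the hindered C10 radical too slowly. The fallback sets out from 15 and 9 and returns at 20, with the acetyl group introduced after the coupling. Lactone 15 is selenenylated (LiHMDS, PhSeBr, THF, −78 °C) to the α-phenylselanyl lactone F1 and oxidised (H2O2, CH2Cl2, 0 °C) to the plain butenolide F2, a less reducible and less acidic acceptor. F2 and 9 are coupled with catalytic Cp2TiCl2, Mn, Me3SiCl and 2,4,6-collidine in THF, which keeps the concentration of trivalent titanium low and delivers the C20 oxygen as the coupled trimethylsilyl ether F3. C-acetylation at C8 (LiHMDS, then N-methoxy-N-methylacetamide) gives the acetylated trimethylsilyl ether F4, and citric acid in methanol at 0 °C removes the trimethylsilyl group to give 20.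

Step 17 (ring D). The phosphine may oligomerise the vinyl ketone, or the C16 enolate may close reversibly onto the C11 carbonyl instead of adding to C13. The fallback sets out from 26 and returns at 27 with a stoichiometric sulfur carrier. Thiophenol with catalytic PhSLi in THF at 0 °C adds to C17 and the resulting enolate closes onto C13 (tandem Michael–Michael) to the tetracyclic phenyl sulfide F5. Oxidation with mCPBA (CH2Cl2, −78 °C) gives the sulfoxide F6, which on warming in toluene undergoes syn-elimination to restore the C16 methylidene of 27.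

Step 19 (C11 hydroxyl). Hydride delivery may show poor facial selectivity, because C10 on C9 also crowds the exo face, and the endo approach would give the 11-epimer. The fallback sets out from 29 and returns at 31, bypassing 30 and step 20. A ketoreductase (NADPH-dependent alcohol dehydrogenase, with glucose and glucose dehydrogenase for cofactor recycling, phosphate buffer/DMSO, 30 °C), selected by screening for the 11S alcohol, would reduce the saturated C11 ketone under catalyst control and leave the conjugated C15 ketone, the lactone and the acetates alone.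

Further compounds
F1 | step 11 | (5S)-3-(phenylselanyl)-5-[(Z)-3-(triethylsilyloxy)prop-1-enyl]dihydrofuran-2(3H)-one (C8 epimers) | O=C1C([Se]c2ccccc2)C[C@@H](/C=C\CO[Si](CC)(CC)CC)O1
F2 | step 11 | (5R)-5-[(Z)-3-(triethylsilyloxy)prop-1-enyl]furan-2(5H)-one | O=C1C=C[C@@H](/C=C\CO[Si](CC)(CC)CC)O1
F3 | step 11 | coupled γ-lactone without acetyl, C20–OSiMe3 | O=C1C[C@H]([C@]2(CO[Si](C)(C)C)[C@@H](O[Si](C)(C)C(C)(C)C)CCC(C)(C)[C@H]2CO[Si](C)(C)C(C)(C)C)[C@@H](/C=C\CO[Si](CC)(CC)CC)O1
F4 | step 11 | C20-O-trimethylsilyl ether of 20 | CC(=O)[C@@H]1C(=O)O[C@H](/C=C\CO[Si](CC)(CC)CC)[C@H]1[C@]2(CO[Si](C)(C)C)[C@@H](O[Si](C)(C)C(C)(C)C)CCC(C)(C)[C@H]2CO[Si](C)(C)C(C)(C)C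
F5 | step 17 | 16,17-dihydro-17-(phenylsulfanyl) derivative of 27 (C16 epimers) | c1ccccc1SCC1C(=O)[C@]23C[C@H]1CC(=O)[C@H]2[C@]4(COC3=O)[C@@H](O[Si](C)(C)C(C)(C)C)CCC(C)(C)[C@H]4CO[Si](C)(C)C(C)(C)C
F6 | step 17 | sulfoxide of F5 | O=S(c1ccccc1)CC1C(=O)[C@]23C[C@H]1CC(=O)[C@H]2[C@]4(COC3=O)[C@@H](O[Si](C)(C)C(C)(C)C)CCC(C)(C)[C@H]4CO[Si](C)(C)C(C)(C)C
F0 | step 19 | none | none
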